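**Route outline**

- Retrosynthesis: the two peri hydroxyls are masked as methoxymethyl ethers and the C1' ester is cut back to a silyl ether. Ring B is then cut at C4–C3, C2–C1 and C1–C8a into an aryl(methoxy)carbene complex of Cr(CO)5, one CO ligand and a terminal alkyne.
- Enabling feature: ring B carries H on C3 and, on C2, a side chain whose first carbon C1' is the oxygen-bearing stereocentre. C2–C3 is therefore a terminal alkyne with a propargylic stereocentre, C1 and C4 are a CO carbon and the carbene carbon, and C4a/C8a with the 5,8-dioxygenated ring A are a hydroquinone-derived phenyl group with one free ortho carbon.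
- Forward: ring A is bought as hydroquinone. The side chain is finished on the alkyne (epoxide opening, silylation, detritylation, oxidation, alkynylation). One benzannulation joins the two fragments and closes ring B, which is then oxidised to the quinone.
- End game: desilylation, isobutyrylation of the C1' hydroxyl, mild removal of the two acetals.
- Stereochemistry: the only stereocentre, C1' (S), is bought in trityl (S)-glycidyl ether. The epoxide is opened at its CH2 carbon and no bond to C1' is broken afterwards.

Key step: step 8

Assumption: atoms are numbered as in 1,4-naphthoquinone (ring B = C1–C4, C4a, C8a; ring A = C4a–C8a) with the side chain C1'–C5' on C2; the planar chirality of the transient arene–Cr(CO)3 complex is left undefined because the metal is removed in the same step.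

**Route**

Step 1
Reactants: 1 trityl (S)-glycidyl ether; 2 2-methyl-1-propenylmagnesium bromide
Product: 3 (S)-5-methyl-1-(trityloxy)hex-4-en-2-ol
Conditions: CuI (10 mol %), THF, −30 to 0 °C; aq NH4Cl
Reagents that add atoms: none
Why: Copper-catalysed Grignard opening of a terminal epoxide is an SN2 attack of the alkenyl cuprate at the unhindered CH2 carbon, so the C–O bond at the stereocentre is untouched and the S configuration of 1 is carried unchanged into 3.

Step 2
Reactants: 3 (S)-5-methyl-1-(trityloxy)hex-4-en-2-ol
Product: 4 tert-butyldimethyl{[(S)-5-methyl-1-(trityloxy)hex-4-en-2-yl]oxy}silane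
Conditions: TBSCl, imidazole, DMF, rt
Reagents that add atoms: tert-butyldimethylsilyl chloride, CC(C)(C)[Si](C)(C)Cl
Why: Imidazole-promoted silylation of the secondary alcohol gives a TBS ether that withstands the coming base, oxidant and chromium chemistry and is a poor leaving group at the future propargylic and benzylic position.

Step 3
Reactants: 4 tert-butyldimethyl{[(S)-5-methyl-1-(trityloxy)hex-4-en-2-yl]oxy}silane
Product: 5 (S)-2-(tert-butyldimethylsilyloxy)-5-methylhex-4-en-1-ol
Conditions: camphorsulfonic acid (10 mol %), MeOH/CH2Cl2, 0 °C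
Reagents that add atoms: none
Why: Acid-catalysed methanolysis cleaves the primary trityl ether by an SN1 path through the trityl cation (trapped as its methyl ether) far faster than a hindered secondary TBS ether is solvolysed at 0 °C, and catalytic sulfonic acid does not protonate the trisubstituted alkene under these conditions.

Step 4
Reactants: 5 (S)-2-(tert-butyldimethylsilyloxy)-5-methylhex-4-en-1-ol
Product: 6 (S)-2-(tert-butyldimethylsilyloxy)-5-methylhex-4-enal
Conditions: TEMPO (10 mol %), PhI(OAc)2, CH2Cl2, rt
Reagents that add atoms: none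
Why: The oxoammonium oxidation (catalytic TEMPO, PhI(OAc)2 as terminal oxidant) stops at the aldehyde under almost neutral conditions, leaves the electron-rich alkene alone and does not enolise the α-silyloxy aldehyde, which is used crude.

Step 5
Reactants: 6 (S)-2-(tert-butyldimethylsilyloxy)-5-methylhex-4-enal
Product: 7 (S)-3-(tert-butyldimethylsilyloxy)-6-methylhept-5-en-1-yne
Conditions: dimethyl (1-diazo-2-oxopropyl)phosphonate, K2CO3, MeOH, 0 °C to rt
Reagents that add atoms: dimethyl (1-diazo-2-oxopropyl)phosphonate, CC(=O)C(=[N+]=[N-])P(=O)(OC)OC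
Why: The Ohira–Bestmann variant of the Seyferth–Gilbert homologation turns the aldehyde into the terminal alkyne through a diazoalkene and a 1,2-hydrogen shift of the derived alkylidene carbene, under carbonate in methanol at low temperature where α-alkoxy aldehydes normally keep their configuration.

Step 6
Reactants: 8 hydroquinone
Product: 9 1,4-bis(methoxymethoxy)benzene
Conditions: NaH, MOMCl, DMF, 0 °C to rt
Reagents that add atoms: chloromethyl methyl ether, COCCl
Why: Williamson alkylation of the bis-phenoxide gives the bis-acetal, chosen because the OCH2OMe group directs ortho-lithiation and can later be removed under far milder conditions than an aryl methyl ether.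

Step 7
Reactants: 9 1,4-bis(methoxymethoxy)benzene; 10 Cr(CO)6
Product: 13 pentacarbonyl[methoxy(2,5-bis(methoxymethoxy)phenyl)methylidene]chromium (CO)5Cr=C(OMe)Ar, via aryllithium 11 (not isolated), via lithium acylchromate 12 (not isolated)
Conditions: n-BuLi, TMEDA, THF, 0 °C; Cr(CO)6, 0 °C to rt; solvent change; MeOTf, CH2Cl2, 0 °C
Reagents that add atoms: methyl trifluoromethanesulfonate, COS(=O)(=O)C(F)(F)F
Why: Directed ortho-metalation beside an acetal oxygen (all four ring positions of 9 are equivalent), addition of the aryllithium to a CO ligand of Cr(CO)6 and O-methylation of the resulting acylchromate constitute the standard Fischer synthesis of an aryl(methoxy)carbene complex.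

Step 8
Reactants: 7 (S)-3-(tert-butyldimethylsilyloxy)-6-methylhept-5-en-1-yne; 13 carbene complex (CO)5Cr=C(OMe)Ar
Product: 15 2-[(S)-1-(tert-butyldimethylsilyloxy)-4-methylpent-3-enyl]-4-methoxy-5,8-bis(methoxymethoxy)-1-naphthol, via tricarbonylchromium naphthol complex 14 (not isolated)
Conditions: THF (0.05 M), 50 °C, argon; then air, Et2O, rt, filtration through Celite
Reagents that add atoms: none
Why: Loss of one CO from the zerovalent chromium carbene 13 (eased by the ortho acetal oxygen) lets the alkyne coordinate and insert into the Cr=C bond with its CH terminus bonding to the carbene carbon (C4–C3), a CO ligand then inserts at the substituted alkyne carbon (C2–C1) to give a chromium-bound dienylketene, and the ketene carbon closes onto the only free ortho carbon of the aryl group (C1–C8a) before tautomerising to the naphthol, held first as the Cr(CO)3 complex 14 and released by air. The closest known reaction type is the Dötz benzannulation of aryl(methoxy)carbene pentacarbonylchromium complexes with terminal alkynes, propargylic silyl ethers included. Ring B, a six-membered carbocycle, is closed by a 6π-electrocyclisation of the dienylketene onto the arene. No stereocentre is formed: C1' arrives with the alkyne and none of its bonds is broken, and the planar chirality of 14 disappears with the metal. The step needs the phenol pathway to win over indene, furan and cyclobutenone formation, which the methoxy donor, the ether solvent, the dilute medium and the moderate temperature favour, while the bulky silyl ether keeps the benzylic C–O bond from ionising. Regiochemistry is set by the size difference between H and the branched silyloxyalkyl group (large group next to the CO-derived carbon) and is in any case without consequence, because ring A is symmetrically substituted and both regioisomers give the same quinone.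

Step 9
Reactants: 15 2-[(S)-1-(tert-butyldimethylsilyloxy)-4-methylpent-3-enyl]-4-methoxy-5,8-bis(methoxymethoxy)-1-naphthol
Product: 16 2-[(S)-1-(tert-butyldimethylsilyloxy)-4-methylpent-3-enyl]-5,8-bis(methoxymethoxy)-1,4-naphthoquinone
Conditions: (NH4)2Ce(NO3)6 (2.2 equiv), MeCN/H2O, 0 °C, 10 min; aq NaHCO3
Reagents that add atoms: water, O
Why: Tetravalent cerium oxidises the ring that bears the free hydroxyl (a p-methoxyphenol) by two one-electron steps, water adds at C4 and methanol leaves, which gives the 1,4-quinone in ring B while the bis-acetal ring A and the silyl ether survive the short exposure at 0 °C.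

Step 10
Reactants: 16 2-[(S)-1-(tert-butyldimethylsilyloxy)-4-methylpent-3-enyl]-5,8-bis(methoxymethoxy)-1,4-naphthoquinone
Product: 17 2-[(S)-1-hydroxy-4-methylpent-3-enyl]-5,8-bis(methoxymethoxy)-1,4-naphthoquinone
Conditions: HF·pyridine, pyridine, THF, 0 °C to rt
Reagents that add atoms: none
Why: Pyridine-buffered HF cleaves the secondary silyl ether through the strong Si–F bond without the basicity of Bu4NF that quinones do not tolerate and without enough acidity to hydrolyse the aryl acetals.

Step 11
Reactants: 17 2-[(S)-1-hydroxy-4-methylpent-3-enyl]-5,8-bis(methoxymethoxy)-1,4-naphthoquinone; 18 isobutyric anhydride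
Product: 19 (S)-1-[5,8-bis(methoxymethoxy)-1,4-dioxo-1,4-dihydronaphthalen-2-yl]-4-methylpent-3-enyl 2-methylpropanoate
Conditions: DMAP (10 mol %), pyridine, CH2Cl2, 0 °C to rt
Reagents that add atoms: none
Why: DMAP-catalysed acyl transfer from the anhydride esterifies the only free hydroxyl, and since the C1'–O bond is not broken the S configuration is kept.

Step 12
Reactants: 19 (S)-1-[5,8-bis(methoxymethoxy)-1,4-dioxo-1,4-dihydronaphthalen-2-yl]-4-methylpent-3-enyl 2-methylpropanoate
Product: 21 isobutyryl alkannin [(S)-1-(5,8-dihydroxy-1,4-dioxo-1,4-dihydronaphthalen-2-yl)-4-methylpent-3-enyl 2-methylpropanoate], via bis(trimethylsilyl) ether 20 (not isolated)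
Conditions: Me3SiBr, 4 Å molecular sieves, CH2Cl2, −30 °C; then aq NaHCO3
Reagents that add atoms: none
Why: Me3SiBr cleaves aryl methoxymethyl ethers at low temperature by silylation of the aryl oxygen and capture of the methoxymethyl cation by bromide, so the peri oxygens stay masked as silyl ethers in 20 until the neutral aqueous work-up and the ester and the alkene never meet a protic acid.

**Compound list**

1 | trityl (S)-glycidyl ether, (S)-2-[(triphenylmethoxy)methyl]oxirane | C1[C@H](O1)COC(c1ccccc1)(c1ccccc1)c1ccccc1 | starting material
2 | 2-methyl-1-propenylmagnesium bromide | CC(C)=C[Mg]Br | starting material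
3 | (S)-5-methyl-1-(trityloxy)hex-4-en-2-ol | CC(C)=CC[C@H](O)COC(c1ccccc1)(c1ccccc1)c1ccccc1 | intermediate
4 | tert-butyldimethyl{[(S)-5-methyl-1-(trityloxy)hex-4-en-2-yl]oxy}silane | CC(C)=CC[C@H](O[Si](C)(C)C(C)(C)C)COC(c1ccccc1)(c1ccccc1)c1ccccc1 | intermediate
5 | (S)-2-(tert-butyldimethylsilyloxy)-5-methylhex-4-en-1-ol | CC(C)=CC[C@H](O[Si](C)(C)C(C)(C)C)CO | intermediate
6 | (S)-2-(tert-butyldimethylsilyloxy)-5-methylhex-4-enal | CC(C)=CC[C@H](O[Si](C)(C)C(C)(C)C)C=O | intermediate
7 | (S)-3-(tert-butyldimethylsilyloxy)-6-methylhept-5-en-1-yne | CC(C)=CC[C@H](O[Si](C)(C)C(C)(C)C)C#C | intermediate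
8 | hydroquinone | Oc1ccc(O)cc1 | starting material
9 | 1,4-bis(methoxymethoxy)benzene | COCOc1ccc(OCOC)cc1 | intermediate
10 | Cr(CO)6, chromium hexacarbonyl | [Cr].[C-]#[O+].[C-]#[O+].[C-]#[O+].[C-]#[O+].[C-]#[O+].[C-]#[O+] | starting material
11 | 2,5-bis(methoxymethoxy)phenyllithium | [Li]c1cc(OCOC)ccc1OCOC | intermediate
12 | lithium pentacarbonyl[2,5-bis(methoxymethoxy)benzoyl]chromate, Li[(CO)5Cr–C(=O)Ar] | [Li+].[O-]C(=[Cr])c1cc(OCOC)ccc1OCOC.[C-]#[O+].[C-]#[O+].[C-]#[O+].[C-]#[O+].[C-]#[O+] | intermediate
13 | pentacarbonyl[methoxy(2,5-bis(methoxymethoxy)phenyl)methylidene]chromium, (CO)5Cr=C(OMe)Ar | COC(=[Cr])c1cc(OCOC)ccc1OCOC.[C-]#[O+].[C-]#[O+].[C-]#[O+].[C-]#[O+].[C-]#[O+] | intermediate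
14 | Cr(CO)3 complex of naphthol 15 (metal on the new ring B, planar chirality undefined) | CC(C)=CC[C@H](O[Si](C)(C)C(C)(C)C)c1cc(OC)c2c(OCOC)ccc(OCOC)c2c1O.[Cr].[C-]#[O+].[C-]#[O+].[C-]#[O+] | intermediate
15 | 2-[(S)-1-(tert-butyldimethylsilyloxy)-4-methylpent-3-enyl]-4-methoxy-5,8-bis(methoxymethoxy)-1-naphthol | CC(C)=CC[C@H](O[Si](C)(C)C(C)(C)C)c1cc(OC)c2c(OCOC)ccc(OCOC)c2c1O | intermediate
16 | 2-[(S)-1-(tert-butyldimethylsilyloxy)-4-methylpent-3-enyl]-5,8-bis(methoxymethoxy)-1,4-naphthoquinone | CC(C)=CC[C@H](O[Si](C)(C)C(C)(C)C)C1=CC(=O)c2c(OCOC)ccc(OCOC)c2C1=O | intermediate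
17 | 2-[(S)-1-hydroxy-4-methylpent-3-enyl]-5,8-bis(methoxymethoxy)-1,4-naphthoquinone | CC(C)=CC[C@H](O)C1=CC(=O)c2c(OCOC)ccc(OCOC)c2C1=O | intermediate
18 | isobutyric anhydride | CC(C)C(=O)OC(=O)C(C)C | starting material
19 | (S)-1-[5,8-bis(methoxymethoxy)-1,4-dioxo-1,4-dihydronaphthalen-2-yl]-4-methylpent-3-enyl 2-methylpropanoate | CC(C)=CC[C@H](OC(=O)C(C)C)C1=CC(=O)c2c(OCOC)ccc(OCOC)c2C1=O | intermediate
20 | (S)-1-[1,4-dioxo-5,8-bis(trimethylsilyloxy)-1,4-dihydronaphthalen-2-yl]-4-methylpent-3-enyl 2-methylpropanoate | CC(C)=CC[C@H](OC(=O)C(C)C)C1=CC(=O)c2c(O[Si](C)(C)C)ccc(O[Si](C)(C)C)c2C1=O | intermediate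
21 | isobutyryl alkannin, (S)-1-(5,8-dihydroxy-1,4-dioxo-1,4-dihydronaphthalen-2-yl)-4-methylpent-3-enyl 2-methylpropanoate | CC(C)=CC[C@H](OC(=O)C(C)C)C1=CC(=O)c2c(O)ccc(O)c2C1=O | target

**Count and risks**

Total: 12 steps. Longest linear sequence: 10 steps (steps 1 to 5, then 8 to 12).

Steps most likely to fail:

1. Step 12. Process: the Lewis acid may activate the C1' isobutyrate. Acyl–oxygen cleavage or ionisation of the C1'–O bond becomes easier as soon as one peri oxygen is unmasked, because the side-chain ring can then adopt the electron-rich tautomeric form. The ester would be lost and the S configuration eroded. Fallback, setting out from 16 and coming back at 21: the acetals are cleaved before the ester exists. Me3SiBr at −30 °C is applied to 16, in which C1' still carries the silyl ether (no acyl group to lose, a poor leaving group). The transient 2-[(S)-1-(tert-butyldimethylsilyloxy)-4-methylpent-3-enyl]-5,8-bis(trimethylsilyloxy)-1,4-naphthoquinone F1 should be hydrolysed on neutral work-up to 1'-O-(tert-butyldimethylsilyl)alkannin F2. Buffered HF·pyridine should then free alkannin F3; should the TBS ether already fall off in the first operation, the material converges on F3. A Steglich esterification (isobutyric acid, N,N'-dicyclohexylcarbodiimide, catalytic DMAP, CH2Cl2, 0 °C) should then acylate only the side-chain hydroxyl, because the two peri hydroxyls are locked in hydrogen bonds to the quinone carbonyls, and give 21.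

2. Step 9. Process: nitric acid released by the oxidant, helped by Lewis-acidic cerium, may hydrolyse an aryl acetal or the silyl ether, after which excess oxidant attacks the still electron-rich ring A and over-oxidation follows. Fallback, setting out from 15 and coming back at 16: a two-electron oxidation by trivalent iodine replaces the metal oxidant. PhI(OAc)2 in MeOH at 0 °C, with acetic acid as the only acid present, should dearomatise the p-methoxyphenol to the quinone monoketal 2-[(S)-1-(tert-butyldimethylsilyloxy)-4-methylpent-3-enyl]-4,4-dimethoxy-5,8-bis(methoxymethoxy)naphthalen-1(4H)-one F4. This is isolated and hydrolysed to 16 on wet silica gel or with dilute aqueous acetic acid in acetone.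

3. Step 5. Process: enolisation of the α-silyloxy aldehyde by carbonate in methanol before the diazophosphonate anion intercepts it, which would erode the enantiomeric purity of the only stereocentre. Fallback, setting out from 6 and coming back at 7: a Corey–Fuchs sequence. CBr4, PPh3 and Zn dust in CH2Cl2 at rt should convert 6 without any base into tert-butyl{[(S)-1,1-dibromo-6-methylhepta-1,5-dien-3-yl]oxy}dimethylsilane F5, in which C1' is no longer α to a carbonyl. n-BuLi (2 equiv, THF, −78 °C) followed by an aqueous quench should then give 7.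

Step 8 is ranked below these three because both partner classes are established substrates of this benzannulation; its usual shortfall is a lower yield through indene, furan or cyclobutenone by-products, which the convergent supply of 7 and 13 can absorb.

**Further compounds**

F1 | step 12 | 2-[(S)-1-(tert-butyldimethylsilyloxy)-4-methylpent-3-enyl]-5,8-bis(trimethylsilyloxy)-1,4-naphthoquinone (not isolated) | CC(C)=CC[C@H](O[Si](C)(C)C(C)(C)C)C1=CC(=O)c2c(O[Si](C)(C)C)ccc(O[Si](C)(C)C)c2C1=O
F2 | step 12 | 1'-O-(tert-butyldimethylsilyl)alkannin, 2-[(S)-1-(tert-butyldimethylsilyloxy)-4-methylpent-3-enyl]-5,8-dihydroxy-1,4-naphthoquinone | CC(C)=CC[C@H](O[Si](C)(C)C(C)(C)C)C1=CC(=O)c2c(O)ccc(O)c2C1=O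
F3 | step 12 | alkannin, 5,8-dihydroxy-2-[(S)-1-hydroxy-4-methylpent-3-enyl]-1,4-naphthoquinone | CC(C)=CC[C@H](O)C1=CC(=O)c2c(O)ccc(O)c2C1=O
F4 | step 9 | 2-[(S)-1-(tert-butyldimethylsilyloxy)-4-methylpent-3-enyl]-4,4-dimethoxy-5,8-bis(methoxymethoxy)naphthalen-1(4H)-one | CC(C)=CC[C@H](O[Si](C)(C)C(C)(C)C)C1=CC(OC)(OC)c2c(OCOC)ccc(OCOC)c2C1=O
F5 | step 5 | tert-butyl{[(S)-1,1-dibromo-6-methylhepta-1,5-dien-3-yl]oxy}dimethylsilane | CC(C)=CC[C@H](O[Si](C)(C)C(C)(C)C)C=C(Br)Br
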